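The 14-membered ring is closed at C1–C14, the bond from the tertiary carbinol carbon to its ring CH2 on the side of the C11=C12 olefin, by a titanium pinacol coupling of an open-chain C25 keto aldehyde. Two carbonyl carbons of like polarity are joined reductively, which forms the ring, the C1–C14 bond and the tertiary alcohol in one operation. The step exploits the C1(OH)–C14H2 unit of the cyclotetradecatriene: C14 enters as an aldehyde, and its temporary hydroxyl, absent from the target, breaks the near-symmetry of the two CH2CH2C(Me)=CH ring arms at C1, so that C1 epimers can be separated and recycled before the hydroxyl is removed by mesylation and hydride reduction.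

Key step: step 15

Numbering used throughout: ring C1 = carbinol carbon, then C2–C14 around the ring so that the olefins are C4=C5 (E, methyl on C4), C7=C8 (Z, methyl on C8) and C11=C12 (E, methyl on C12); side chain C1′–C7′ with C2′ bonded to C1. The target is (1R,2′R).

Remark on stereocontrol: the two ring arms at C1 are identical for four carbons, so C1 can only be set in the ring closure itself, under the influence of C2′. That induction (methyl versus CH2R) is expected to be modest; the route therefore relies on separation and recycling at the diol stage rather than on high selectivity.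

Step 1
Reactants: 1 nerol, (2Z)-3,7-dimethylocta-2,6-dien-1-ol
Product: 2 neryl chloride, (2Z)-1-chloro-3,7-dimethylocta-2,6-diene
Conditions: PPh3, Cl3CC(O)CCl3, CH2Cl2, 0 °C
Reagents that add atoms: hexachloroacetone, ClC(Cl)(Cl)C(=O)C(Cl)(Cl)Cl
Why: Appel-type chlorination through an alkoxyphosphonium ion replaces the primary allylic hydroxyl by SN2 without allylic shift or loss of the Z geometry.

Step 2
Reactants: 2 neryl chloride; 3 but-3-yn-1-ol
Product: 5 (3E,6Z)-3,7,11-trimethyldodeca-3,6,10-trien-1-ol, via E-alkenylalane 4 (not isolated)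
Conditions: 3, Me3Al (3 equiv), Cp2ZrCl2 (0.25 equiv), CH2Cl2, 25 °C; then 2, Pd(PPh3)4 (5 mol %), THF, 25 °C; dilute HCl
Reagents that add atoms: trimethylaluminium, C[Al](C)C
Why: Negishi zirconium-catalysed carboalumination adds methyl and aluminium syn across the alkyne, and the E-alkenylalane couples at the primary carbon of the allylic chloride under zerovalent palladium catalysis with retention of both olefin geometries, which gives the skipped C4=C5/C7=C8 diene.

Step 3
Reactants: 5 (3E,6Z)-3,7,11-trimethyldodeca-3,6,10-trien-1-ol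
Product: 6 (2E,6Z,9E)-2,6,10-trimethyldodeca-2,6,9-triene-1,12-diol
Conditions: SeO2 (0.3 equiv), t-BuOOH, salicylic acid (cat.), CH2Cl2, 25 °C
Reagents that add atoms: selenium dioxide, O=[Se]=O (catalytic oxygen carrier); tert-butyl hydroperoxide, CC(C)(C)OO
Why: Sharpless allylic oxidation (ene reaction, then [2,3]-shift) attacks the most accessible terminal isopropylidene group and hydroxylates its E-methyl group.

Step 4
Reactants: 6 (2E,6Z,9E)-2,6,10-trimethyldodeca-2,6,9-triene-1,12-diol
Product: 7 (3E,6Z,10E)-12-bromo-3,7,11-trimethyldodeca-3,6,10-trien-1-ol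
Conditions: NBS, Me2S, CH2Cl2, −20 to 0 °C
Reagents that add atoms: N-bromosuccinimide, O=C1CCC(=O)N1Br
Why: Corey–Kim halogenation converts only the allylic alcohol into the bromide through an alkoxysulfonium salt and leaves the saturated primary alcohol untouched.

Step 5
Reactants: 7 (3E,6Z,10E)-12-bromo-3,7,11-trimethyldodeca-3,6,10-trien-1-ol; 8 1,3-dithiane
Product: 10 (3E,6Z,10E)-12-(1,3-dithian-2-yl)-3,7,11-trimethyldodeca-3,6,10-trien-1-ol, via 2-lithio-1,3-dithiane 9 (not isolated)
Conditions: 8 (2.3 equiv), n-BuLi (2.2 equiv), THF, −30 °C; then 7, −78 to −20 °C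
Reagents that add atoms: none
Why: Corey–Seebach alkylation, in which the dithiane anion (in excess because the free hydroxyl consumes one equivalent) displaces the primary allylic bromide by SN2 and brings in C14 as a masked aldehyde.

Step 6
Reactants: 10 (3E,6Z,10E)-12-(1,3-dithian-2-yl)-3,7,11-trimethyldodeca-3,6,10-trien-1-ol
Product: 11 2-[(2E,6Z,9E)-12-iodo-2,6,10-trimethyldodeca-2,6,9-trien-1-yl]-1,3-dithiane
Conditions: I2, PPh3, imidazole, CH2Cl2, 0 °C
Reagents that add atoms: iodine, II
Why: Appel iodination of the primary alcohol under Garegg–Samuelsson conditions.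

Step 7
Reactants: 12 (R)-4-benzyl-1,3-oxazolidin-2-one; 13 hex-5-enoyl chloride
Product: 14 (R)-4-benzyl-3-(hex-5-enoyl)-1,3-oxazolidin-2-one
Conditions: Et3N, DMAP (cat.), CH2Cl2, 0 to 25 °C
Reagents that add atoms: none
Why: DMAP-catalysed N-acylation of the Evans auxiliary.

Step 8
Reactants: 14 (R)-4-benzyl-3-(hex-5-enoyl)-1,3-oxazolidin-2-one
Product: 16 (R)-4-benzyl-3-[(2R)-2-methylhex-5-enoyl]-1,3-oxazolidin-2-one, via sodium Z-enolate 15 (not isolated)
Conditions: NaN(SiMe3)2, THF, −78 °C; MeI, −78 °C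
Reagents that add atoms: iodomethane, CI
Why: Evans alkylation, in which the chelated Z-enolate is methylated on the face opposite the benzyl group and so sets C2′ as R.

Step 9
Reactants: 16 (R)-4-benzyl-3-[(2R)-2-methylhex-5-enoyl]-1,3-oxazolidin-2-one
Product: 17 (2R)-N-methoxy-N,2-dimethylhex-5-enamide
Conditions: MeNHOMe·HCl, Me3Al, CH2Cl2, 0 to 25 °C; dilute HCl
Reagents that add atoms: N,O-dimethylhydroxylamine hydrochloride, CNOC.Cl
Why: Weinreb aminolysis with the aluminium amide cleaves the exocyclic acyl group without touching the new stereocenter and returns the auxiliary.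

Step 10
Reactants: 17 (2R)-N-methoxy-N,2-dimethylhex-5-enamide; 18 methacrolein
Product: 19 (2R,5E)-N-methoxy-N,2,6-trimethyl-7-oxohept-5-enamide
Conditions: second-generation Grubbs catalyst RuCl2(=CHPh)(PCy3)(H2IMes) (5 mol %), 18 (5 equiv), CH2Cl2, 40 °C
Reagents that add atoms: none
Why: Olefin cross-metathesis of the terminal olefin with excess methacrolein gives the trisubstituted enal with high E selectivity.

Step 11
Reactants: 19 (2R,5E)-N-methoxy-N,2,6-trimethyl-7-oxohept-5-enamide
Product: 20 (2R,5E)-7-hydroxy-N-methoxy-N,2,6-trimethylhept-5-enamide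
Conditions: NaBH4, CeCl3·7H2O, MeOH, −40 °C
Reagents that add atoms: none
Why: Luche reduction gives clean 1,2-reduction of the enal and leaves the Weinreb amide intact.

Step 12
Reactants: 20 (2R,5E)-7-hydroxy-N-methoxy-N,2,6-trimethylhept-5-enamide
Product: 21 (2R,5E)-7-[(tert-butyldiphenylsilyl)oxy]-N-methoxy-N,2,6-trimethylhept-5-enamide
Conditions: t-BuPh2SiCl, imidazole, CH2Cl2, 25 °C
Reagents that add atoms: tert-butyl(chloro)diphenylsilane, CC(C)(C)[Si](Cl)(c1ccccc1)c1ccccc1
Why: Silylation of the primary allylic alcohol with a group that survives organolithium, Lewis-acidic titanium and hydride conditions.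

Step 13
Reactants: 11 2-[(2E,6Z,9E)-12-iodo-2,6,10-trimethyldodeca-2,6,9-trien-1-yl]-1,3-dithiane; 21 (2R,5E)-7-[(tert-butyldiphenylsilyl)oxy]-N-methoxy-N,2,6-trimethylhept-5-enamide
Product: 23 (2E,6R,10E,13Z,17E)-1-[(tert-butyldiphenylsilyl)oxy]-19-(1,3-dithian-2-yl)-2,6,10,14,18-pentamethylnonadeca-2,10,13,17-tetraen-7-one, via alkyllithium 22 (not isolated)
Conditions: 11, t-BuLi (2.1 equiv), Et2O, −78 °C; then 21, THF, −78 to −40 °C; 1 M HCl
Reagents that add atoms: none
Why: Iodine–lithium exchange at −78 °C outruns deprotonation of the dithiane, and the primary alkyllithium adds once to the Weinreb amide through the chelated tetrahedral adduct (Weinreb ketone synthesis) without epimerizing C2′.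

Step 14
Reactants: 23 (2E,6R,10E,13Z,17E)-1-[(tert-butyldiphenylsilyl)oxy]-19-(1,3-dithian-2-yl)-2,6,10,14,18-pentamethylnonadeca-2,10,13,17-tetraen-7-one
Product: 24 (3E,7Z,10E,15R,18E)-20-[(tert-butyldiphenylsilyl)oxy]-3,7,11,15,19-pentamethyl-14-oxoicosa-3,7,10,18-tetraenal
Conditions: MeI, CaCO3, MeCN–H2O (4:1), 45 °C
Reagents that add atoms: water, O
Why: S-Methylation turns the dithiane into a leaving group, and buffered hydrolysis frees the aldehyde under near-neutral conditions that spare the silyl ether, the ketone α-stereocenter and the β,γ-olefin.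

Step 15
Reactants: 24 (3E,7Z,10E,15R,18E)-20-[(tert-butyldiphenylsilyl)oxy]-3,7,11,15,19-pentamethyl-14-oxoicosa-3,7,10,18-tetraenal
Product: 25 (1R,4E,7Z,11E)-1-{(2R,5E)-7-[(tert-butyldiphenylsilyl)oxy]-6-methylhept-5-en-2-yl}-4,8,12-trimethylcyclotetradeca-4,7,11-triene-1,14-diol, both C14 epimers, separated from the 1S diols on silica
Conditions: TiCl3(DME)1.5, Zn–Cu couple, DME, 25 °C, 24 added by syringe pump over 30 h (final 0.003 M); 10% aq. K2CO3
Reagents that add atoms: none
Why: Low-valent titanium (TiCl3 reduced by Zn–Cu) transfers one electron to each carbonyl, and the titanium-bound ketyls at C1 and C14 couple on the metal to a titanium pinacolate that is stable at 25 °C and gives the 1,14-diol on hydrolysis; the closest known reaction is the McMurry titanium pinacol macrocyclization of keto aldehydes to 14-membered cembranoid 1,2-diols. The one ring closed is the cyclotetradecatriene, by intramolecular head-to-tail reductive coupling of the chain termini C1 and C14 on titanium under high dilution. The new stereocenter C14 is uncontrolled and irrelevant because step 17 erases it. The new stereocenter C1 is controlled only by 1,2-induction from C2′: in the ketyl conformer with C2′–H eclipsing the bulky C1–O–Ti bond, coupling anti to the C3′ chain gives 1R, but methyl and chain differ little, so only modest selectivity is expected. The step needs ring closure instead of dimerization (secured by syringe-pump dilution), a stop at the diol instead of the olefin (secured by 25 °C) and no ketyl attack on the olefins (titanium ketyls do not add to unactivated trisubstituted olefins). The temporary C14 hydroxyl makes the two ring arms at C1 different, so 1R and 1S diols should separate on silica, and the 1S diols are cleaved with NaIO4 back to 24 and recycled.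

Step 16
Reactants: 25 (1R)-1,14-diol, both C14 epimers
Product: 26 14-methanesulfonate of 25
Conditions: MsCl, Et3N, CH2Cl2, −30 to 0 °C
Reagents that add atoms: methanesulfonyl chloride, CS(=O)(=O)Cl
Why: Sulfonylation is selective for the secondary C14 hydroxyl because the tertiary C1 hydroxyl is too hindered.

Step 17
Reactants: 26 14-methanesulfonate of 25
Product: 28 tert-butyldiphenylsilyl ether of the target at O7′, via 1,14-epoxide 27 (not isolated)
Conditions: LiEt3BH (6 equiv), THF, 0 to 25 °C
Reagents that add atoms: none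
Why: The hydride reagent deprotonates the C1 hydroxyl, the alkoxide displaces the vicinal mesylate to give the 1,14-epoxide, and LiEt3BH opens this trisubstituted epoxide by SN2 at the less substituted C14, which leaves the C1–O bond and its configuration untouched.

Step 18
Reactants: 28 tert-butyldiphenylsilyl ether of the target
Product: 29 (1R,4E,7Z,11E)-1-[(2R,5E)-7-hydroxy-6-methylhept-5-en-2-yl]-4,8,12-trimethylcyclotetradeca-4,7,11-trien-1-ol (target)
Conditions: Bu4NF, THF, 25 °C
Reagents that add atoms: none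
Why: Fluoride cleaves the silyl ether and frees the primary allylic alcohol.

Compound list
1 | nerol | CC(C)=CCC/C(C)=C\CO | starting material
2 | neryl chloride | CC(C)=CCC/C(C)=C\CCl | intermediate
3 | but-3-yn-1-ol | C#CCCO | starting material
4 | [(1E)-4-(dimethylalumanyloxy)-2-methylbut-1-en-1-yl]dimethylalumane | C[Al](C)OCC/C(C)=C/[Al](C)C | intermediate
5 | (3E,6Z)-3,7,11-trimethyldodeca-3,6,10-trien-1-ol | OCC/C(C)=C/C/C=C(/C)CCC=C(C)C | intermediate
6 | (2E,6Z,9E)-2,6,10-trimethyldodeca-2,6,9-triene-1,12-diol | OCC/C(C)=C/C/C=C(/C)CC/C=C(\C)CO | intermediate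
7 | (3E,6Z,10E)-12-bromo-3,7,11-trimethyldodeca-3,6,10-trien-1-ol | OCC/C(C)=C/C/C=C(/C)CC/C=C(\C)CBr | intermediate
8 | 1,3-dithiane | C1CSCSC1 | starting material
9 | 2-lithio-1,3-dithiane | [Li]C1SCCCS1 | intermediate
10 | (3E,6Z,10E)-12-(1,3-dithian-2-yl)-3,7,11-trimethyldodeca-3,6,10-trien-1-ol | OCC/C(C)=C/C/C=C(/C)CC/C=C(\C)CC1SCCCS1 | intermediate
11 | 2-[(2E,6Z,9E)-12-iodo-2,6,10-trimethyldodeca-2,6,9-trien-1-yl]-1,3-dithiane | ICC/C(C)=C/C/C=C(/C)CC/C=C(\C)CC1SCCCS1 | intermediate
12 | (R)-4-benzyl-1,3-oxazolidin-2-one | O=C1N[C@H](Cc2ccccc2)CO1 | starting material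
13 | hex-5-enoyl chloride | C=CCCCC(=O)Cl | starting material
14 | (R)-4-benzyl-3-(hex-5-enoyl)-1,3-oxazolidin-2-one | C=CCCCC(=O)N1[C@H](Cc2ccccc2)COC1=O | intermediate
15 | sodium (Z)-enolate of 14 | [Na+].[O-]/C(=C\CCC=C)N1[C@H](Cc2ccccc2)COC1=O | intermediate
16 | (R)-4-benzyl-3-[(2R)-2-methylhex-5-enoyl]-1,3-oxazolidin-2-one | C=CCC[C@@H](C)C(=O)N1[C@H](Cc2ccccc2)COC1=O | intermediate
17 | (2R)-N-methoxy-N,2-dimethylhex-5-enamide | C=CCC[C@@H](C)C(=O)N(C)OC | intermediate
18 | methacrolein | CC(=C)C=O | starting material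
19 | (2R,5E)-N-methoxy-N,2,6-trimethyl-7-oxohept-5-enamide | O=C/C(C)=C/CC[C@@H](C)C(=O)N(C)OC | intermediate
20 | (2R,5E)-7-hydroxy-N-methoxy-N,2,6-trimethylhept-5-enamide | OC/C(C)=C/CC[C@@H](C)C(=O)N(C)OC | intermediate
21 | (2R,5E)-7-[(tert-butyldiphenylsilyl)oxy]-N-methoxy-N,2,6-trimethylhept-5-enamide | CC(C)(C)[Si](OC/C(C)=C/CC[C@@H](C)C(=O)N(C)OC)(c1ccccc1)c1ccccc1 | intermediate
22 | [(3E,6Z,10E)-12-(1,3-dithian-2-yl)-3,7,11-trimethyldodeca-3,6,10-trien-1-yl]lithium | [Li]CC/C(C)=C/C/C=C(/C)CC/C=C(\C)CC1SCCCS1 | intermediate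
23 | (2E,6R,10E,13Z,17E)-1-[(tert-butyldiphenylsilyl)oxy]-19-(1,3-dithian-2-yl)-2,6,10,14,18-pentamethylnonadeca-2,10,13,17-tetraen-7-one | CC(C)(C)[Si](OC/C(C)=C/CC[C@@H](C)C(=O)CC/C(C)=C/C/C=C(/C)CC/C=C(\C)CC1SCCCS1)(c1ccccc1)c1ccccc1 | intermediate
24 | (3E,7Z,10E,15R,18E)-20-[(tert-butyldiphenylsilyl)oxy]-3,7,11,15,19-pentamethyl-14-oxoicosa-3,7,10,18-tetraenal | CC(C)(C)[Si](OC/C(C)=C/CC[C@@H](C)C(=O)CC/C(C)=C/C/C=C(/C)CC/C=C(\C)CC=O)(c1ccccc1)c1ccccc1 | intermediate
25 | (1R,4E,7Z,11E)-1-{(2R,5E)-7-[(tert-butyldiphenylsilyl)oxy]-6-methylhept-5-en-2-yl}-4,8,12-trimethylcyclotetradeca-4,7,11-triene-1,14-diol, both C14 epimers | C/C1=C/C/C=C(\C)CC[C@@](O)([C@H](C)CC/C=C(\C)CO[Si](c2ccccc2)(c2ccccc2)C(C)(C)C)C(O)C/C(C)=C/CC1 | intermediate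
26 | 14-methanesulfonate of 25, both C14 epimers | C/C1=C/C/C=C(\C)CC[C@@](O)([C@H](C)CC/C=C(\C)CO[Si](c2ccccc2)(c2ccccc2)C(C)(C)C)C(OS(C)(=O)=O)C/C(C)=C/CC1 | intermediate
27 | 1,14-epoxide derived from 26, C1 configured as in 25, both C14 epimers | C/C1=C/C/C=C(\C)CC[C@@]2(OC2C/C(C)=C/CC1)[C@H](C)CC/C=C(\C)CO[Si](c3ccccc3)(c3ccccc3)C(C)(C)C | intermediate
28 | (1R,4E,7Z,11E)-1-{(2R,5E)-7-[(tert-butyldiphenylsilyl)oxy]-6-methylhept-5-en-2-yl}-4,8,12-trimethylcyclotetradeca-4,7,11-trien-1-ol | C/C1=C/C/C=C(\C)CC[C@@](O)([C@H](C)CC/C=C(\C)CO[Si](c2ccccc2)(c2ccccc2)C(C)(C)C)CC/C(C)=C/CC1 | intermediate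
29 | (1R,4E,7Z,11E)-1-[(2R,5E)-7-hydroxy-6-methylhept-5-en-2-yl]-4,8,12-trimethylcyclotetradeca-4,7,11-trien-1-ol | C/C1=C/C/C=C(\C)CC[C@@](O)([C@H](C)CC/C=C(\C)CO)CC/C(C)=C/CC1 | target

Total step count: 18. Longest linear sequence: 12 steps (steps 1–6, then 13–18; the branch of steps 7–12, then 13–18, is equally long).

Steps most likely to fail

Step 15. The chain ends may couple between molecules, the aldehyde may be reduced or the pinacolate deoxygenated before the ring closes, and the face selectivity at C1 may be low. Fallback, setting out from 24 and returning at 28: NaBH4 in CH2Cl2–MeOH at −78 °C should reduce only the aldehyde and give the hydroxy ketone F1. I2, PPh3 and imidazole should turn it into the iodo ketone F2. Slow addition of F2 to SmI2 and HMPA in THF (intramolecular samarium Barbier reaction, in which the reduced primary carbon C14 adds to the C1 ketone) would close the same C1–C14 bond and give 28 directly.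

Step 3. The oxidation may also attack the allylic CH2 groups of the two inner trisubstituted olefins or run on to the enal. Fallback, setting out from 2 and returning at 6: the SeO2/t-BuOOH oxidation is done first on neryl chloride 2, whose C2=C3 olefin is deactivated by the allylic chlorine, to give (2E,6Z)-8-chloro-2,6-dimethylocta-2,6-dien-1-ol F3. Alkenylalane 4 (made from 3 with one extra equivalent of Me3Al to cap the hydroxyl) is then coupled with F3 under Pd(PPh3)4 as in step 2, which should give diol 6.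

Step 14. The S-alkylative hydrolysis may be slow, and during it the C11=C12 olefin may move into conjugation with the new aldehyde. Fallback, setting out from 10 and returning at 24: MeI and CaCO3 in MeOH–HC(OMe)3 should exchange the dithiane for a dimethyl acetal while the molecule is still a simple alcohol, giving the hydroxy acetal F4. I2, PPh3 and imidazole give the iodo acetal F5. t-BuLi gives the alkyllithium F6, which is acylated with 21 as in step 13 to the keto acetal F7. Pyridinium p-toluenesulfonate in wet acetone at 25 °C should then free aldehyde 24 just before the coupling.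

Further compounds
F1 | step 15 | (2E,6R,10E,13Z,17E)-1-[(tert-butyldiphenylsilyl)oxy]-20-hydroxy-2,6,10,14,18-pentamethylicosa-2,10,13,17-tetraen-7-one | CC(C)(C)[Si](OC/C(C)=C/CC[C@@H](C)C(=O)CC/C(C)=C/C/C=C(/C)CC/C=C(\C)CCO)(c1ccccc1)c1ccccc1
F2 | step 15 | (2E,6R,10E,13Z,17E)-1-[(tert-butyldiphenylsilyl)oxy]-20-iodo-2,6,10,14,18-pentamethylicosa-2,10,13,17-tetraen-7-one | CC(C)(C)[Si](OC/C(C)=C/CC[C@@H](C)C(=O)CC/C(C)=C/C/C=C(/C)CC/C=C(\C)CCI)(c1ccccc1)c1ccccc1
F3 | step 3 | (2E,6Z)-8-chloro-2,6-dimethylocta-2,6-dien-1-ol | OC/C(C)=C/CC/C(C)=C\CCl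
F4 | step 14 | (3E,6Z,10E)-13,13-dimethoxy-3,7,11-trimethyltrideca-3,6,10-trien-1-ol | OCC/C(C)=C/C/C=C(/C)CC/C=C(\C)CC(OC)OC
F5 | step 14 | (3E,7Z,10E)-13-iodo-1,1-dimethoxy-3,7,11-trimethyltrideca-3,7,10-triene | ICC/C(C)=C/C/C=C(/C)CC/C=C(\C)CC(OC)OC
F6 | step 14 | [(3E,6Z,10E)-13,13-dimethoxy-3,7,11-trimethyltrideca-3,6,10-trien-1-yl]lithium | [Li]CC/C(C)=C/C/C=C(/C)CC/C=C(\C)CC(OC)OC
F7 | step 14 | dimethyl acetal of 24 at C1 | CC(C)(C)[Si](OC/C(C)=C/CC[C@@H](C)C(=O)CC/C(C)=C/C/C=C(/C)CC/C=C(\C)CC(OC)OC)(c1ccccc1)c1ccccc1
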